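**Plan** (labdane numbering: C7 carbinol, C8(17) exocyclic alkene, C11 peroxy-bearing CH, C12=C13 ring alkene, C14 ring CH2, C15 hemiacetal CH, C16 formyl)

1. Retrosynthesis first opens the 1,2-dioxepine at the hemiacetal bond O–C15 and cuts C11–O, leaving a (12E)-7β-silyloxy-labda-8(17),12-dien-16-al with C15 masked as a dimethyl acetal.
2. C13–C14 is then cut across a temporary 2-ethoxytetrahydrofuran ring (C13, C14, C15, O, C16). C16 (formyl carbon) and C15 (hemiacetal carbon) are both oxygenated and flank the C13–C14 unit, so a C16–O–C15 acetal bridge can hold a C14 radical five atoms from the alkyne carbon C13.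
3. Further cuts: C13–C16 (formaldehyde), C12≡C13 (one-carbon homologation of C12), C7–O (allylic oxidation) and the C8–O bond of (+)-sclareolide.
4. Forward: the decalin comes from sclareolide, followed by the alkyne, the 8(17)-alkene and the 7β-hydroxyl. The temporary oxolane ring is closed by the C13–C14 bond and then opened to the enal. O2 is introduced at C11, and the 1,2-dioxepine closes last by hemiacetalization.
5. Stereochemistry: C5, C9, C10 from sclareolide; C7 by axial hydride delivery to the 7-ketone; C11 by attack of O2 on the dienolate face anti to C10; C15 by equilibration; the C12=C13 geometry by the s-trans dienolate and the final ring.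

Key step: step 10

Assumption: the C15 hemiacetal centre equilibrates through the open hydroperoxy aldehyde, and the (15R) epimer of the target (15-OH cis to the C11 substituent) is taken to be the thermodynamically preferred one.

**Route**

Step 1
Reactants: 1 (+)-sclareolide
Product: 2 sclareolide lactol (8α,12-epoxy-13,14,15,16-tetranorlabdan-12-ol; both anomers)
Conditions: i-Bu2AlH, CH2Cl2, −78 °C; aq. KNaC4H4O6
Reagents that add atoms: none
Why: Half-reduction of a γ-lactone by a hindered aluminium hydride should stop at the lactol because the tetrahedral aluminate survives at low temperature, and the anomeric centre formed is of no consequence.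

Step 2
Reactants: 2 sclareolide lactol
Product: 4 14,15,16-trinorlabd-12-yn-8α-ol (propargyl group on C9; tertiary 8α-hydroxyl; 8β-methyl), via hydroxy aldehyde 3 (not isolated)
Conditions: dimethyl (1-diazo-2-oxopropyl)phosphonate, K2CO3, MeOH, rt
Reagents that add atoms: dimethyl (1-diazo-2-oxopropyl)phosphonate, CC(=O)C(=[N+]=[N-])P(=O)(OC)OC
Why: Seyferth–Gilbert homologation in the Ohira–Bestmann version should act on the open aldehyde tautomer 3 (C12) and supply the terminal alkyne carbon C13 under mild base that leaves C9 untouched.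

Step 3
Reactants: 4 14,15,16-trinorlabd-12-yn-8α-ol
Product: 6 14,15,16-trinorlabd-8(17)-en-12-yne, via chlorosulfite 5 (not isolated)
Conditions: SOCl2, pyridine, CH2Cl2, −78 °C
Reagents that add atoms: none
Why: E2 elimination of the chlorosulfite should give mainly the exocyclic 8(17)-alkene, because the equatorial C8–O bond has no anti-periplanar ring hydrogen and pyridine must take a proton from the C17 methyl group (regioselective dehydration of an equatorial tertiary alcohol).

Step 4
Reactants: 6 14,15,16-trinorlabd-8(17)-en-12-yne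
Product: 7 14,15,16-trinorlabd-8(17)-en-12-yn-7α-ol (axial hydroxyl)
Conditions: SeO2 (cat.), t-BuOOH, CH2Cl2, rt
Reagents that add atoms: tert-butyl hydroperoxide, CC(C)(C)OO; selenium dioxide, O=[Se]=O (catalytic oxygen carrier)
Why: Riley allylic oxidation (ene reaction at the exocyclic methylene, then 2,3-sigmatropic shift) should hydroxylate the ring methylene C7 rather than the methine C9 and deliver oxygen axially to give the 7α-alcohol, whose configuration is corrected in steps 5 and 6.

Step 5
Reactants: 7 14,15,16-trinorlabd-8(17)-en-12-yn-7α-ol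
Product: 8 14,15,16-trinorlabd-8(17)-en-12-yn-7-one
Conditions: Dess–Martin periodinane, CH2Cl2, 0 °C to rt
Reagents that add atoms: none
Why: Dess–Martin oxidation should convert the secondary allylic alcohol into the exo-methylene ketone under conditions that spare the alkyne and offer no nucleophile to the enone.

Step 6
Reactants: 8 14,15,16-trinorlabd-8(17)-en-12-yn-7-one
Product: 9 14,15,16-trinorlabd-8(17)-en-12-yn-7β-ol (equatorial hydroxyl)
Conditions: NaBH4, CeCl3·7H2O, MeOH, −78 °C
Reagents that add atoms: none
Why: Luche reduction should give clean 1,2-reduction, and axial delivery of hydride to C7 from the α face places the hydroxyl equatorial (7β), which sets the C7 stereocentre of the target.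

Step 7
Reactants: 9 14,15,16-trinorlabd-8(17)-en-12-yn-7β-ol
Product: 10 7β-(tert-butyldimethylsilyloxy)-14,15,16-trinorlabd-8(17)-en-12-yne
Conditions: t-BuMe2SiCl, imidazole, DMF, rt
Reagents that add atoms: tert-butyldimethylsilyl chloride, CC(C)(C)[Si](C)(C)Cl
Why: Silylation of the secondary alcohol shields it from the organolithium, bromoacetalization, radical and base steps that follow.

Step 8
Reactants: 10 7β-(tert-butyldimethylsilyloxy)-14,15,16-trinorlabd-8(17)-en-12-yne
Product: 12 7β-(tert-butyldimethylsilyloxy)-14,15-dinorlabd-8(17)-en-12-yn-16-ol (propargylic alcohol), via lithium acetylide 11 (not isolated)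
Conditions: n-BuLi, THF, −78 °C; (CH2O)n, −78 °C to rt; H2O
Reagents that add atoms: paraformaldehyde (as formaldehyde), C=O
Why: Addition of the lithium acetylide to formaldehyde is a standard hydroxymethylation and installs C16 with its oxygen.

Step 9
Reactants: 12 7β-(tert-butyldimethylsilyloxy)-14,15-dinorlabd-8(17)-en-12-yn-16-ol
Product: 13 16-O-(2-bromo-1-ethoxyethyl) ether of 12 (bromoacetal; both epimers at the acetal carbon, the future C15; BrCH2 is the future C14)
Conditions: ethyl vinyl ether, N-bromosuccinimide, CH2Cl2, −40 °C to 0 °C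
Reagents that add atoms: ethyl vinyl ether, C=COCC; N-bromosuccinimide, O=C1CCC(=O)N1Br
Why: Bromoetherification of the electron-rich enol ether, with the primary alcohol capturing the bromo-oxocarbenium ion, should give the mixed bromoacetal much faster than N-bromosuccinimide can attack the 8(17)-alkene.

Step 10
Reactants: 13 bromoacetal
Product: 14 7β-(tert-butyldimethylsilyloxy)-15-ethoxy-15,16-epoxylabda-8(17),12-diene (4-alkylidene-2-ethoxytetrahydrofuran; both C15 epimers; both C12=C13 geometric isomers)
Conditions: Bu3SnH (slow addition), AIBN (cat.), toluene, 80 °C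
Reagents that add atoms: none
Why: Bu3Sn• abstracts bromine from 13 and the primary C14 radical adds to the alkyne carbon C13 in a chain process, after which the σ-vinyl radical at C12 takes a hydrogen atom from Bu3SnH (or by harmless 1,5-transfer from C20 or C1, followed by stannane reduction). The closest known reaction type is the Ueno–Stork haloacetal radical cyclization onto a propargylic ether. The one ring closed is the temporary 2-ethoxytetrahydrofuran (C13, C14, C15, O, C16), formed in the 5-exo-dig mode. No permanent stereocentre is created: C15 forms as both epimers and is unmasked later, and the C12=C13 geometry (hydrogen delivery past the smaller C16 methylene should favour C11 syn to C14) is erased and reset through the dienolate of step 14. The step needs 5-exo closure to outrun direct reduction of the C14 radical and 6-endo attack at C12, which the short C–O bonds of the 3-oxa tether and slow stannane addition should secure, while the remote 8(17)-alkene and the silyl ether lie out of reach of both radical centres.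

Step 11
Reactants: 14 4-alkylidene-2-ethoxytetrahydrofuran
Product: 15 7β-(tert-butyldimethylsilyloxy)-15,15-(propane-1,3-diyldithio)labda-8(17),12-dien-16-ol (C15 as a 1,3-dithiane; free allylic C16 alcohol; both geometric isomers)
Conditions: HS(CH2)3SH, BF3·OEt2, CH2Cl2, −40 °C to −10 °C
Reagents that add atoms: propane-1,3-dithiol, SCCCS
Why: Lewis-acid transthioacetalization of a lactol ether should open the temporary ring, because the C15 oxocarbenium ion is captured twice by sulfur to give the stable dithiane and releases the C16 hydroxyl.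

Step 12
Reactants: 15 dithiane alcohol
Product: 16 (12E)-7β-(tert-butyldimethylsilyloxy)-15,15-(propane-1,3-diyldithio)labda-8(17),12-dien-16-al
Conditions: MnO2, CH2Cl2, rt
Reagents that add atoms: none
Why: Activated MnO2 oxidizes only the allylic primary alcohol and leaves the dithiane alone; the α-branched enal should settle in the E form, and any Z isomer carried on converges in step 14.

Step 13
Reactants: 16 enal dithiane
Product: 17 (12E)-7β-(tert-butyldimethylsilyloxy)-15,15-dimethoxylabda-8(17),12-dien-16-al
Conditions: PhI(OCOCF3)2, MeOH, rt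
Reagents that add atoms: methanol, CO
Why: Oxidative dethioacetalization with a trivalent iodine reagent in methanol should activate sulfur and let methanol capture the thionium ions, exchanging the dithiane for a dimethyl acetal that is stable to base and removable by dilute acid in the presence of a peroxide.

Step 14
Reactants: 17 enal dimethyl acetal
Product: 19 (11S,12E)-7β-(tert-butyldimethylsilyloxy)-11-hydroperoxy-15,15-dimethoxylabda-8(17),12-dien-16-al, via potassium dienolate 18 (not isolated)
Conditions: KN(SiMe3)2, THF, −78 °C; O2, −78 °C; AcOH, −78 °C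
Reagents that add atoms: dioxygen, O=O
Why: Proposed new method: γ-deprotonation at C11 (the only acidic site once C15 is an acetal) should give the s-trans potassium dienolate 18, which transfers an electron to triplet O2 and combines with it at the γ-terminus C11, since addition at the fully substituted α-carbon C13 breaks the conjugation and is reversible, and protonation at −78 °C should release the hydroperoxide before Kornblum–DeLaMare elimination sets in; the s-trans dienolate returns the (12E)-enal, and O2 is expected to approach C11 anti to the quaternary C10 with C9–H in the diene plane, which gives (11S), the (11R) epimer being removed by chromatography; the closest known reaction type is the base-mediated γ-hydroperoxidation of α,β-unsaturated ketones through their dienolates, which has not been shown on an acyclic α-branched enal.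

Step 15
Reactants: 19 hydroperoxy enal dimethyl acetal
Product: 21 CNP0269954.2, (11S,12E,15R)-11,15-epidioxy-7β,15-dihydroxylabda-8(17),12-dien-16-al, via hydroperoxy dial 20 (not isolated)
Conditions: HF (aq.), MeCN, 0 °C to rt
Reagents that add atoms: water, O
Why: Aqueous HF should hydrolyse the dimethyl acetal and cleave the silyl ether, and the 11-hydroperoxide of 20 then adds to the saturated C15 aldehyde to close the seven-membered peroxy-hemiacetal (ring-chain tautomerism), the E alkene keeping the conjugated C16 aldehyde out of reach and C15 settling by equilibration.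

**Compound list**

1 | (+)-sclareolide | O=C1C[C@@H]2[C@@]3(C)CCCC(C)(C)[C@@H]3CC[C@@]2(C)O1 | starting material
2 | sclareolide lactol (8α,12-epoxy-13,14,15,16-tetranorlabdan-12-ol; both anomers) | OC1C[C@@H]2[C@@]3(C)CCCC(C)(C)[C@@H]3CC[C@@]2(C)O1 | intermediate
3 | 8α-hydroxy-13,14,15,16-tetranorlabdan-12-al (open hydroxy aldehyde) | O=CC[C@@H]1[C@@]2(C)CCCC(C)(C)[C@@H]2CC[C@@]1(C)O | intermediate (not isolated)
4 | 14,15,16-trinorlabd-12-yn-8α-ol | C#CC[C@@H]1[C@@]2(C)CCCC(C)(C)[C@@H]2CC[C@@]1(C)O | intermediate
5 | 8α-chlorosulfite of 4 | C#CC[C@@H]1[C@@]2(C)CCCC(C)(C)[C@@H]2CC[C@@]1(C)OS(=O)Cl | intermediate (not isolated)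
6 | 14,15,16-trinorlabd-8(17)-en-12-yne | C=C1[C@H](CC#C)[C@@]2(C)CCCC(C)(C)[C@@H]2CC1 | intermediate
7 | 14,15,16-trinorlabd-8(17)-en-12-yn-7α-ol | C=C1[C@H](CC#C)[C@@]2(C)CCCC(C)(C)[C@@H]2C[C@H]1O | intermediate
8 | 14,15,16-trinorlabd-8(17)-en-12-yn-7-one | C=C1[C@H](CC#C)[C@@]2(C)CCCC(C)(C)[C@@H]2CC1=O | intermediate
9 | 14,15,16-trinorlabd-8(17)-en-12-yn-7β-ol | C=C1[C@H](CC#C)[C@@]2(C)CCCC(C)(C)[C@@H]2C[C@@H]1O | intermediate
10 | 7β-(tert-butyldimethylsilyloxy)-14,15,16-trinorlabd-8(17)-en-12-yne | C=C1[C@H](CC#C)[C@@]2(C)CCCC(C)(C)[C@@H]2C[C@@H]1O[Si](C)(C)C(C)(C)C | intermediate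
11 | lithium acetylide of 10 | C=C1[C@H](CC#C[Li])[C@@]2(C)CCCC(C)(C)[C@@H]2C[C@@H]1O[Si](C)(C)C(C)(C)C | intermediate (not isolated)
12 | 7β-(tert-butyldimethylsilyloxy)-14,15-dinorlabd-8(17)-en-12-yn-16-ol | C=C1[C@H](CC#CCO)[C@@]2(C)CCCC(C)(C)[C@@H]2C[C@@H]1O[Si](C)(C)C(C)(C)C | intermediate
13 | 16-O-(2-bromo-1-ethoxyethyl) ether of 12 (both acetal epimers) | C=C1[C@H](CC#CCOC(CBr)OCC)[C@@]2(C)CCCC(C)(C)[C@@H]2C[C@@H]1O[Si](C)(C)C(C)(C)C | intermediate
14 | 7β-(tert-butyldimethylsilyloxy)-15-ethoxy-15,16-epoxylabda-8(17),12-diene (both C15 epimers; both C12=C13 isomers) | C=C1[C@H](CC=C3COC(OCC)C3)[C@@]2(C)CCCC(C)(C)[C@@H]2C[C@@H]1O[Si](C)(C)C(C)(C)C | intermediate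
15 | 7β-(tert-butyldimethylsilyloxy)-15,15-(propane-1,3-diyldithio)labda-8(17),12-dien-16-ol (both C12=C13 isomers) | C=C1[C@H](CC=C(CO)CC3SCCCS3)[C@@]2(C)CCCC(C)(C)[C@@H]2C[C@@H]1O[Si](C)(C)C(C)(C)C | intermediate
16 | (12E)-7β-(tert-butyldimethylsilyloxy)-15,15-(propane-1,3-diyldithio)labda-8(17),12-dien-16-al | C=C1[C@H](C/C=C(/C=O)CC3SCCCS3)[C@@]2(C)CCCC(C)(C)[C@@H]2C[C@@H]1O[Si](C)(C)C(C)(C)C | intermediate
17 | (12E)-7β-(tert-butyldimethylsilyloxy)-15,15-dimethoxylabda-8(17),12-dien-16-al | C=C1[C@H](C/C=C(/C=O)CC(OC)OC)[C@@]2(C)CCCC(C)(C)[C@@H]2C[C@@H]1O[Si](C)(C)C(C)(C)C | intermediate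
18 | potassium dienolate of 17 (C16–O⁻, C13=C16, (11E)-C11=C12) | C=C1[C@H](/C=C/C(=C[O-])CC(OC)OC)[C@@]2(C)CCCC(C)(C)[C@@H]2C[C@@H]1O[Si](C)(C)C(C)(C)C.[K+] | intermediate (not isolated)
19 | (11S,12E)-7β-(tert-butyldimethylsilyloxy)-11-hydroperoxy-15,15-dimethoxylabda-8(17),12-dien-16-al | C=C1[C@H]([C@@H](OO)/C=C(/C=O)CC(OC)OC)[C@@]2(C)CCCC(C)(C)[C@@H]2C[C@@H]1O[Si](C)(C)C(C)(C)C | intermediate
20 | (11S,12E)-11-hydroperoxy-7β-hydroxylabda-8(17),12-diene-15,16-dial | C=C1[C@H]([C@@H](OO)/C=C(/C=O)CC=O)[C@@]2(C)CCCC(C)(C)[C@@H]2C[C@@H]1O | intermediate (not isolated)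
21 | CNP0269954.2, (11S,12E,15R)-11,15-epidioxy-7β,15-dihydroxylabda-8(17),12-dien-16-al | C=C1[C@H]([C@@H]2C=C(C=O)C[C@H](O)OO2)[C@@]2(C)CCCC(C)(C)[C@@H]2C[C@@H]1O | target

**Count**

Total steps: 15. Longest linear sequence: 15.

**Steps most likely to fail**

1. Step 14 (proposed new method). O2 may instead attack the α-carbon C13, with loss of the formyl carbon. The face selectivity at C11 may be poor. The peroxide anion may dehydrate to the 11-ketone before it is protonated. Fallback with known chemistry, from 17: O-silylation of the potassium dienolate with Et3SiCl should give the 1-(triethylsilyloxy)-1,3-diene F1. N-Bromosuccinimide in THF at −78 °C should brominate its γ-terminus (γ-halogenation of a silyl dienol ether) to the 11-bromo enal F2. Silver-assisted perhydrolysis (ethereal H2O2, AgOSO2CF3, 0 °C) should then exchange bromide for the hydroperoxy group. This returns to the route at 19, where the C11 epimers are separated.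

2. Step 15. Acid-induced fragmentation or dehydration of the allylic hydroperoxide may compete with the slower silyl ether cleavage while aldehyde and hydroperoxide are both free. Fallback, from 19: anhydrous acid (pyridinium p-toluenesulfonate, CH2Cl2, molecular sieves) should first close the dioxepine by intramolecular transacetalization to the cyclic methyl peroxyacetal F3, in which the peroxide is a more robust dialkyl peroxide. HF·pyridine in THF should then free the 7-hydroxyl to give the desilylated methyl peroxyacetal F4. Exchange of methoxy for hydroxy in dilute aqueous H2SO4/THF returns to the route at 21.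

3. Step 11. The Lewis acid may ionize the allylic C16–O bond (giving allylic sulfides) or remove the silyl ether instead of opening the ring at C15. Fallback, from 14: mild hydrolysis (AcOH, H2O, THF) should give the lactol F5. NaBH4 in MeOH should reduce it to the 15,16-diol F6. Swern oxidation should give the 15,16-dial F7. Kinetically selective acetalization of the saturated C15 aldehyde beside the conjugated C16 aldehyde (HC(OMe)3, MeOH, CeCl3·7H2O, 0 °C) then returns to the route at 17.

**Further compounds**

F1 | step 14 | 1-(triethylsilyloxy)-1,3-diene from 17 ((11E); C16 enol ether geometry undefined) | C=C1[C@H](/C=C/C(=CO[Si](CC)(CC)CC)CC(OC)OC)[C@@]2(C)CCCC(C)(C)[C@@H]2C[C@@H]1O[Si](C)(C)C(C)(C)C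
F2 | step 14 | (12E)-11-bromo-7β-(tert-butyldimethylsilyloxy)-15,15-dimethoxylabda-8(17),12-dien-16-al (both C11 epimers) | C=C1[C@H](C(Br)/C=C(/C=O)CC(OC)OC)[C@@]2(C)CCCC(C)(C)[C@@H]2C[C@@H]1O[Si](C)(C)C(C)(C)C
F3 | step 15 | (11S)-7β-(tert-butyldimethylsilyloxy)-11,15-epidioxy-15-methoxylabda-8(17),12-dien-16-al (both C15 epimers) | C=C1[C@H]([C@@H]2C=C(C=O)CC(OC)OO2)[C@@]2(C)CCCC(C)(C)[C@@H]2C[C@@H]1O[Si](C)(C)C(C)(C)C
F4 | step 15 | (11S)-11,15-epidioxy-7β-hydroxy-15-methoxylabda-8(17),12-dien-16-al (both C15 epimers) | C=C1[C@H]([C@@H]2C=C(C=O)CC(OC)OO2)[C@@]2(C)CCCC(C)(C)[C@@H]2C[C@@H]1O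
F5 | step 11 | 7β-(tert-butyldimethylsilyloxy)-15,16-epoxylabda-8(17),12-dien-15-ol (lactol; both anomers; both C12=C13 isomers) | C=C1[C@H](CC=C3COC(O)C3)[C@@]2(C)CCCC(C)(C)[C@@H]2C[C@@H]1O[Si](C)(C)C(C)(C)C
F6 | step 11 | 7β-(tert-butyldimethylsilyloxy)labda-8(17),12-diene-15,16-diol (both C12=C13 isomers) | C=C1[C@H](CC=C(CO)CCO)[C@@]2(C)CCCC(C)(C)[C@@H]2C[C@@H]1O[Si](C)(C)C(C)(C)C
F7 | step 11 | (12E)-7β-(tert-butyldimethylsilyloxy)labda-8(17),12-diene-15,16-dial | C=C1[C@H](C/C=C(/C=O)CC=O)[C@@]2(C)CCCC(C)(C)[C@@H]2C[C@@H]1O[Si](C)(C)C(C)(C)C
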